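**Plan**

1. Locants (target carbocycle): C1 (quaternary; CH3 and pyrone), C2 (H and (E)-pent-2-en-2-yl, C1′–C5′, attached through C2′), C3/C4 (epoxide), C5(CH3)=C6H; C7 is the carbon on C1 that becomes pyrone C6. Feature: C7 (carboxyl level) and C2′ sit cis across C1–C2 and C2′=C3′ is a γ,δ-alkene seen from C7, which is the retron of an ester-enolate Claisen shift across C1–C2.
2. Cuts: (a) the pyrone ring back to a C7 carboxyl (triketide from a β-keto ester dianion); (b) epoxide C4–O back to a trans-3,4-diol and C3–O back to a C4 ketone with C3–H; (c) C1–C2 by retro-Ireland–Claisen, which restores the C3′–O bond and opens the cyclohexene to a ten-membered (Z,Z)-dienyl lactone; (d) the lactone at C4–C5 (vinyl iodide plus aldehyde) and at the ester C–O, giving two halves that both come from one (Z)-vinyl iodide.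
3. Forward: vinyl iodide 8 → acid 11 and carbinol 15 → ester 16 → NHK closure of the ten-membered lactone 20 (temporary ring) → Ireland–Claisen contraction to the cyclohexene 23 → pyrone built on C7 → oxirane closed last.
4. Stereochemistry: the C3′ carbinol (CBS reduction) is relayed through the ring-enforced boat transition state to C1 and C2; C3 (from the Roche ester) is chosen to match this and is re-set later; C3/C4 of the epoxide come from substrate control (enolate hydroxylation anti to the pentenyl group, hydroxyl-directed reduction, invertive ring closure).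

Key step: step 13

Remark 1: the (R)-Roche ester is used because C3 of the lactone must be S to match the (R)-carbinol in the boat transition state (C3–H in the alkene plane by allylic strain); both enantiomers are commercial.
Remark 2: C4 is carried as a TBS-protected carbinol rather than at the ketone level, because an open-chain C4 ketone would be β,γ-unsaturated and epimerisable at C3; the C4 configuration is erased at enone 33 and is drawn as the Felkin–Anh (4R) epimer, the other epimer following the same steps.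
Remark 3: the lactone α-carbon (C1) is carried as the S epimer that the common building block provides; both epimers give the same planar ketene acetal.

**Route**

Step 1
Reactants: 1 methyl (R)-3-hydroxy-2-methylpropanoate
Product: 2 methyl (R)-3-[(tert-butyldimethylsilyl)oxy]-2-methylpropanoate
Conditions: TBSCl, imidazole, CH2Cl2, 0 °C → rt
Reagents that add atoms: tert-butyldimethylsilyl chloride, CC(C)(C)[Si](C)(C)Cl
Why: Imidazole-promoted silyl ether formation at the primary alcohol is routine and leaves the α-stereocentre untouched.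

Step 2
Reactants: 2 methyl (R)-3-[(tert-butyldimethylsilyl)oxy]-2-methylpropanoate
Product: 3 (R)-3-[(tert-butyldimethylsilyl)oxy]-2-methylpropanal
Conditions: DIBAL-H (1.05 equiv), CH2Cl2, −78 °C; Rochelle salt work-up
Reagents that add atoms: none
Why: DIBAL-H half-reduction at −78 °C stops at the tetrahedral aluminate, so the aldehyde is released only on work-up and is used crude to avoid α-epimerisation.

Step 3
Reactants: 3 (R)-3-[(tert-butyldimethylsilyl)oxy]-2-methylpropanal; 4 ethyltriphenylphosphonium iodide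
Product: 8 tert-butyl{[(2S,3Z)-4-iodo-2-methylpent-3-en-1-yl]oxy}dimethylsilane, via ethylidenetriphenylphosphorane 5 (not isolated), via (1-iodoethyl)triphenylphosphonium iodide 6 (not isolated), via (1-iodoethylidene)triphenylphosphorane 7 (not isolated)
Conditions: n-BuLi, THF, 0 °C; I2, −78 °C; NaHMDS, −78 → −20 °C; then 3, −78 °C → rt
Reagents that add atoms: iodine, II
Why: Stork–Zhao iodo-olefination (Wittig reaction of the non-stabilised α-iodo ylide 7) gives the trisubstituted vinyl iodide with iodine cis to the branched carbon (Z), the geometry both halves of the lactone need.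

Step 4
Reactants: 8 tert-butyl{[(2S,3Z)-4-iodo-2-methylpent-3-en-1-yl]oxy}dimethylsilane
Product: 9 (2S,3Z)-4-iodo-2-methylpent-3-en-1-ol
Conditions: CSA (10 mol %), MeOH, 0 °C → rt
Reagents that add atoms: none
Why: Acid-catalysed methanolysis cleaves the primary silyl ether while the vinyl iodide is inert.

Step 5
Reactants: 9 (2S,3Z)-4-iodo-2-methylpent-3-en-1-ol
Product: 11 (2S,3Z)-4-iodo-2-methylpent-3-enoic acid, via (2S,3Z)-4-iodo-2-methylpent-3-enal 10 (not isolated)
Conditions: TEMPO (20 mol %), PhI(OAc)2 (2.2 equiv), MeCN/H2O 1:1, rt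
Reagents that add atoms: water, O
Why: Oxoammonium-mediated oxidation (TEMPO/PhI(OAc)2) takes the alcohol through aldehyde 10 and its hydrate to the acid under near-neutral conditions that should not move the β,γ-double bond, and the C2 configuration is immaterial because this carbon is later enolised.

Step 6
Reactants: 8 tert-butyl{[(2S,3Z)-4-iodo-2-methylpent-3-en-1-yl]oxy}dimethylsilane; 12 N-methoxy-N-methylpropanamide
Product: 14 (4Z,6S)-7-[(tert-butyldimethylsilyl)oxy]-4,6-dimethylhept-4-en-3-one, via alkenyllithium 13 (not isolated)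
Conditions: t-BuLi (2.1 equiv), Et2O, −78 °C; then 12, −78 → −20 °C; cold aq. NH4Cl
Reagents that add atoms: none
Why: Iodine–lithium exchange proceeds with retention of alkene geometry and the Weinreb ketone synthesis stops at the chelated tetrahedral adduct, so the Z-enone forms without over-addition and is taken on directly.

Step 7
Reactants: 14 (4Z,6S)-7-[(tert-butyldimethylsilyl)oxy]-4,6-dimethylhept-4-en-3-one
Product: 15 (3R,4Z,6S)-7-[(tert-butyldimethylsilyl)oxy]-4,6-dimethylhept-4-en-3-ol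
Conditions: (S)-Me-CBS (0.3 equiv), catecholborane, toluene, −78 °C
Reagents that add atoms: none
Why: Corey–Bakshi–Shibata reduction with the α-methylalkenyl group as the large and ethyl as the small substituent delivers hydride 1,2 to one carbonyl face and should set the 3R carbinol, the sense in which the (S)-catalyst turns acetophenone into (R)-1-phenylethanol.

Step 8
Reactants: 15 (3R,4Z,6S)-7-[(tert-butyldimethylsilyl)oxy]-4,6-dimethylhept-4-en-3-ol; 11 (2S,3Z)-4-iodo-2-methylpent-3-enoic acid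
Product: 16 (3R,4Z,6S)-7-[(tert-butyldimethylsilyl)oxy]-4,6-dimethylhept-4-en-3-yl (2S,3Z)-4-iodo-2-methylpent-3-enoate
Conditions: EDC·HCl, DMAP (cat.), CH2Cl2, 0 °C → rt
Reagents that add atoms: none
Why: Steglich esterification (carbodiimide activation, DMAP acyl transfer) joins the two halves with retention at the carbinol carbon, and epimerisation of the acid α-centre would be harmless.

Step 9
Reactants: 16 (3R,4Z,6S)-7-[(tert-butyldimethylsilyl)oxy]-4,6-dimethylhept-4-en-3-yl (2S,3Z)-4-iodo-2-methylpent-3-enoate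
Product: 17 (3R,4Z,6S)-7-hydroxy-4,6-dimethylhept-4-en-3-yl (2S,3Z)-4-iodo-2-methylpent-3-enoate
Conditions: CSA (10 mol %), MeOH/CH2Cl2, 0 °C
Reagents that add atoms: none
Why: Mild acidic methanolysis removes the primary silyl ether and leaves the hindered allylic ester and the vinyl iodide intact.

Step 10
Reactants: 17 (3R,4Z,6S)-7-hydroxy-4,6-dimethylhept-4-en-3-yl (2S,3Z)-4-iodo-2-methylpent-3-enoate
Product: 18 (3R,4Z,6S)-4,6-dimethyl-7-oxohept-4-en-3-yl (2S,3Z)-4-iodo-2-methylpent-3-enoate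
Conditions: Dess–Martin periodinane, NaHCO3, CH2Cl2, 0 °C; used at once
Reagents that add atoms: none
Why: Buffered Dess–Martin oxidation gives the α-methyl-β,γ-unsaturated aldehyde under non-basic conditions, and immediate use avoids epimerisation at C3 or conjugation.

Step 11
Reactants: 18 (3R,4Z,6S)-4,6-dimethyl-7-oxohept-4-en-3-yl (2S,3Z)-4-iodo-2-methylpent-3-enoate
Product: 19 (3S,4Z,6R,7S,8Z,10R)-10-ethyl-6-hydroxy-3,5,7,9-tetramethyl-3,6,7,10-tetrahydro-2H-oxecin-2-one
Conditions: CrCl2 (10 equiv), NiCl2 (1 mol %), degassed DMSO/THF, rt, substrate added slowly to about 2 mM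
Reagents that add atoms: none
Why: Intramolecular Nozaki–Hiyama–Kishi reaction, in which nickel activates the vinyl iodide and the resulting vinylchromium(III) species adds only to the aldehyde with retention of the Z geometry while high dilution favours the ten-membered ring; the new C4 carbinol is drawn as the Felkin–Anh epimer and is oxidised later.

Step 12
Reactants: 19 (3S,4Z,6R,7S,8Z,10R)-10-ethyl-6-hydroxy-3,5,7,9-tetramethyl-3,6,7,10-tetrahydro-2H-oxecin-2-one
Product: 20 (3S,4Z,6R,7S,8Z,10R)-6-[(tert-butyldimethylsilyl)oxy]-10-ethyl-3,5,7,9-tetramethyl-3,6,7,10-tetrahydro-2H-oxecin-2-one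
Conditions: TBSOTf, 2,6-lutidine, CH2Cl2, −78 → 0 °C
Reagents that add atoms: tert-butyldimethylsilyl trifluoromethanesulfonate, CC(C)(C)[Si](C)(C)OS(=O)(=O)C(F)(F)F
Why: Silylation with the silyl triflate and a hindered base protects the flanked allylic alcohol quickly under non-nucleophilic conditions, before the C4 hydroxyl can attack the lactone carbonyl.

Step 13
Reactants: 20 (3S,4Z,6R,7S,8Z,10R)-6-[(tert-butyldimethylsilyl)oxy]-10-ethyl-3,5,7,9-tetramethyl-3,6,7,10-tetrahydro-2H-oxecin-2-one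
Product: 23 (1R,4R,5S,6R)-4-[(tert-butyldimethylsilyl)oxy]-1,3,5-trimethyl-6-[(2E)-pent-2-en-2-yl]cyclohex-2-ene-1-carboxylic acid, via trimethylsilyl ketene acetal 21 (not isolated), via trimethylsilyl ester 22 (not isolated)
Conditions: TMSCl/Et3N, then LDA, THF, −78 °C (internal quench); then toluene, 90 °C; aq. citric acid/THF
Reagents that add atoms: none
Why: LDA removes the doubly activated C1 proton of 20 in the presence of TMSCl, so the dienolate is O-silylated at once to ketene acetal 21 (its endocyclic C7=C1 bond necessarily cis), and on warming a concerted suprafacial [3,3] shift forms C1–C2 as the lactone C3′–O bond breaks, giving silyl ester 22 and, after hydrolysis, acid 23; this is an Ireland–Claisen ring contraction of a macrocyclic allylic lactone, a known reaction type for ten-membered rings. The six-membered carbocycle closes transannularly: the four-atom tether C3–C4–C5=C6 already joins the two termini, so only a boat-like pericyclic array is possible and the ten-membered ring contracts to the cyclohexene. C1 is set by this ring-enforced boat, which holds C7 and C2′ eclipsed and therefore cis on the new ring, and both C1 epimers of 20 converge in planar 21. C2 is set by the (R)-carbinol centre: the new bond forms on the alkene face that carries the departing oxygen, with the ethyl group pseudo-equatorial, which also makes the pentenyl double bond E. The step needs boat over chair, E over Z, and rearrangement over vinylogous β-elimination of the C4 silyloxy group; the ring with its two Z alkenes secures the first, the carbinol centre together with the matched C3 methyl group the second, and immediate silylation at −78 °C the third.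

Step 14
Reactants: 23 (1R,4R,5S,6R)-4-[(tert-butyldimethylsilyl)oxy]-1,3,5-trimethyl-6-[(2E)-pent-2-en-2-yl]cyclohex-2-ene-1-carboxylic acid
Product: 24 {(1R,4R,5S,6R)-4-[(tert-butyldimethylsilyl)oxy]-1,3,5-trimethyl-6-[(2E)-pent-2-en-2-yl]cyclohex-2-en-1-yl}methanol
Conditions: LiAlH4, THF, 0 → 45 °C
Reagents that add atoms: none
Why: Lithium aluminium hydride reduces the hindered α-quaternary acid to the neopentyl alcohol while the silyl ether and the alkenes are inert.

Step 15
Reactants: 24 {(1R,4R,5S,6R)-4-[(tert-butyldimethylsilyl)oxy]-1,3,5-trimethyl-6-[(2E)-pent-2-en-2-yl]cyclohex-2-en-1-yl}methanol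
Product: 25 (1R,4R,5S,6R)-4-[(tert-butyldimethylsilyl)oxy]-1,3,5-trimethyl-6-[(2E)-pent-2-en-2-yl]cyclohex-2-ene-1-carbaldehyde
Conditions: Dess–Martin periodinane, CH2Cl2, rt
Reagents that add atoms: none
Why: Dess–Martin oxidation gives the non-enolisable α-quaternary aldehyde.

Step 16
Reactants: 25 (1R,4R,5S,6R)-4-[(tert-butyldimethylsilyl)oxy]-1,3,5-trimethyl-6-[(2E)-pent-2-en-2-yl]cyclohex-2-ene-1-carbaldehyde; 26 methyl 2-methyl-3-oxopentanoate
Product: 28 methyl 5-hydroxy-2,4-dimethyl-3-oxo-5-{(1R,4R,5S,6R)-4-[(tert-butyldimethylsilyl)oxy]-1,3,5-trimethyl-6-[(2E)-pent-2-en-2-yl]cyclohex-2-en-1-yl}pentanoate (mixture of epimers at chain C2/C4/C5), via ketoester dianion 27 (not isolated)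
Conditions: 26, NaH, THF, 0 °C; n-BuLi, 0 °C; then 25, −78 → 0 °C
Reagents that add atoms: none
Why: The β-keto ester dianion reacts at its more nucleophilic terminal (γ) carbon in an aldol addition to the non-enolisable aldehyde, and the three new stereocentres all disappear in the next two steps.

Step 17
Reactants: 28 methyl 5-hydroxy-2,4-dimethyl-3-oxo-5-{(1R,4R,5S,6R)-4-[(tert-butyldimethylsilyl)oxy]-1,3,5-trimethyl-6-[(2E)-pent-2-en-2-yl]cyclohex-2-en-1-yl}pentanoate
Product: 29 methyl 2,4-dimethyl-3,5-dioxo-5-{(1R,4R,5S,6R)-4-[(tert-butyldimethylsilyl)oxy]-1,3,5-trimethyl-6-[(2E)-pent-2-en-2-yl]cyclohex-2-en-1-yl}pentanoate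
Conditions: Dess–Martin periodinane, CH2Cl2, rt
Reagents that add atoms: none
Why: Dess–Martin oxidation of the β-hydroxy ketone gives the β,δ-diketo ester (triketide), which holds all carbons of the pyrone.

Step 18
Reactants: 29 methyl 2,4-dimethyl-3,5-dioxo-5-{(1R,4R,5S,6R)-4-[(tert-butyldimethylsilyl)oxy]-1,3,5-trimethyl-6-[(2E)-pent-2-en-2-yl]cyclohex-2-en-1-yl}pentanoate
Product: 30 4-hydroxy-3,5-dimethyl-6-{(1R,4R,5S,6R)-4-[(tert-butyldimethylsilyl)oxy]-1,3,5-trimethyl-6-[(2E)-pent-2-en-2-yl]cyclohex-2-en-1-yl}-2H-pyran-2-one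
Conditions: DBU, toluene, 60 °C; aq. citric acid work-up
Reagents that add atoms: none
Why: Base-mediated enolisation of the δ-ketone and O-acylation by the methyl ester (lactonisation with loss of methanol) closes the 4-hydroxy-2-pyranone ring.

Step 19
Reactants: 30 4-hydroxy-3,5-dimethyl-6-{(1R,4R,5S,6R)-4-[(tert-butyldimethylsilyl)oxy]-1,3,5-trimethyl-6-[(2E)-pent-2-en-2-yl]cyclohex-2-en-1-yl}-2H-pyran-2-one
Product: 31 2-methoxy-3,5-dimethyl-6-{(1R,4R,5S,6R)-4-[(tert-butyldimethylsilyl)oxy]-1,3,5-trimethyl-6-[(2E)-pent-2-en-2-yl]cyclohex-2-en-1-yl}-4H-pyran-4-one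
Conditions: MeOTf, CH2Cl2, rt; then aq. NaHCO3
Reagents that add atoms: methyl trifluoromethanesulfonate, COS(=O)(=O)C(F)(F)F
Why: The neutral 4-hydroxy-2-pyranone is methylated by the hard alkylating agent at its more nucleophilic lactone carbonyl oxygen, and loss of the proton on bicarbonate work-up gives the 2-methoxy-4-pyranone regioisomer (O-alkylation of a vinylogous acid).

Step 20
Reactants: 31 2-methoxy-3,5-dimethyl-6-{(1R,4R,5S,6R)-4-[(tert-butyldimethylsilyl)oxy]-1,3,5-trimethyl-6-[(2E)-pent-2-en-2-yl]cyclohex-2-en-1-yl}-4H-pyran-4-one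
Product: 32 2-{(1R,4R,5S,6R)-4-hydroxy-1,3,5-trimethyl-6-[(2E)-pent-2-en-2-yl]cyclohex-2-en-1-yl}-6-methoxy-3,5-dimethyl-4H-pyran-4-one
Conditions: HF·pyridine, pyridine, THF, 0 °C → rt
Reagents that add atoms: none
Why: Fluoride-mediated desilylation with buffered HF·pyridine frees the C4 allylic alcohol without touching the methoxypyranone.

Step 21
Reactants: 32 2-{(1R,4R,5S,6R)-4-hydroxy-1,3,5-trimethyl-6-[(2E)-pent-2-en-2-yl]cyclohex-2-en-1-yl}-6-methoxy-3,5-dimethyl-4H-pyran-4-one
Product: 33 2-methoxy-3,5-dimethyl-6-{(1R,5S,6R)-1,3,5-trimethyl-4-oxo-6-[(2E)-pent-2-en-2-yl]cyclohex-2-en-1-yl}-4H-pyran-4-one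
Conditions: Dess–Martin periodinane, CH2Cl2, rt
Reagents that add atoms: none
Why: Dess–Martin oxidation of the allylic alcohol gives the C4 enone and erases the C4 stereocentre.

Step 22
Reactants: 33 2-methoxy-3,5-dimethyl-6-{(1R,5S,6R)-1,3,5-trimethyl-4-oxo-6-[(2E)-pent-2-en-2-yl]cyclohex-2-en-1-yl}-4H-pyran-4-one
Product: 35 2-{(1R,5S,6R)-5-hydroxy-1,3,5-trimethyl-4-oxo-6-[(2E)-pent-2-en-2-yl]cyclohex-2-en-1-yl}-6-methoxy-3,5-dimethyl-4H-pyran-4-one, via potassium dienolate 34 (not isolated)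
Conditions: KHMDS, THF, −78 °C; then 3-phenyl-2-(phenylsulfonyl)oxaziridine, −78 → −40 °C
Reagents that add atoms: 3-phenyl-2-(phenylsulfonyl)oxaziridine, O=S(=O)(N1OC1c1ccccc1)c1ccccc1
Why: C3–H is the only enolisable position (C1 is quaternary), and the cross-conjugated dienolate takes up electrophilic oxygen from the N-sulfonyloxaziridine (Davis oxidation) at C3 on the face anti to the adjacent pseudo-axial C2 pentenyl group, so the new hydroxyl should end up trans to that group as the target requires.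

Step 23
Reactants: 35 2-{(1R,5S,6R)-5-hydroxy-1,3,5-trimethyl-4-oxo-6-[(2E)-pent-2-en-2-yl]cyclohex-2-en-1-yl}-6-methoxy-3,5-dimethyl-4H-pyran-4-one
Product: 36 2-{(1R,4S,5S,6R)-4,5-dihydroxy-1,3,5-trimethyl-6-[(2E)-pent-2-en-2-yl]cyclohex-2-en-1-yl}-6-methoxy-3,5-dimethyl-4H-pyran-4-one
Conditions: Me4NBH(OAc)3, MeCN/AcOH, −30 °C
Reagents that add atoms: none
Why: Hydroxyl-directed reduction (Evans–Saksena type), in which the C3 hydroxyl replaces an acetate on boron and hydride is delivered intramolecularly to the same face of the C4 carbonyl, should give the trans-3,4-diol by 1,2-reduction of the enone.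

Step 24
Reactants: 36 2-{(1R,4S,5S,6R)-4,5-dihydroxy-1,3,5-trimethyl-6-[(2E)-pent-2-en-2-yl]cyclohex-2-en-1-yl}-6-methoxy-3,5-dimethyl-4H-pyran-4-one
Product: 38 2-methoxy-3,5-dimethyl-6-{(1S,2R,3R,6R)-1,3,5-trimethyl-2-[(2E)-pent-2-en-2-yl]-7-oxabicyclo[4.1.0]hept-4-en-3-yl}-4H-pyran-4-one (target CNP0352631.1), via C4 mesylate 37 (not isolated)
Conditions: Ms2O, Et3N, CH2Cl2, −20 °C; then DBU, 0 °C → rt
Reagents that add atoms: none
Why: Selective mesylation of the secondary allylic alcohol and base-induced intramolecular Williamson displacement by the tertiary C3 alkoxide close the oxirane with inversion at C4, which puts the epoxide on the face opposite the pentenyl group.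

**Compound list**

1 | methyl (R)-3-hydroxy-2-methylpropanoate | COC(=O)[C@H](C)CO | starting material
2 | methyl (R)-3-[(tert-butyldimethylsilyl)oxy]-2-methylpropanoate | COC(=O)[C@H](C)CO[Si](C)(C)C(C)(C)C | intermediate
3 | (R)-3-[(tert-butyldimethylsilyl)oxy]-2-methylpropanal | O=C[C@H](C)CO[Si](C)(C)C(C)(C)C | intermediate
4 | ethyltriphenylphosphonium iodide | CC[P+](c1ccccc1)(c1ccccc1)c1ccccc1.[I-] | starting material
5 | ethylidenetriphenylphosphorane | CC=P(c1ccccc1)(c1ccccc1)c1ccccc1 | intermediate (not isolated)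
6 | (1-iodoethyl)triphenylphosphonium iodide | CC(I)[P+](c1ccccc1)(c1ccccc1)c1ccccc1.[I-] | intermediate (not isolated)
7 | (1-iodoethylidene)triphenylphosphorane | CC(I)=P(c1ccccc1)(c1ccccc1)c1ccccc1 | intermediate (not isolated)
8 | tert-butyl{[(2S,3Z)-4-iodo-2-methylpent-3-en-1-yl]oxy}dimethylsilane | C/C(I)=C/[C@H](C)CO[Si](C)(C)C(C)(C)C | intermediate
9 | (2S,3Z)-4-iodo-2-methylpent-3-en-1-ol | C/C(I)=C/[C@H](C)CO | intermediate
10 | (2S,3Z)-4-iodo-2-methylpent-3-enal | C/C(I)=C/[C@H](C)C=O | intermediate (not isolated)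
11 | (2S,3Z)-4-iodo-2-methylpent-3-enoic acid | C/C(I)=C/[C@H](C)C(=O)O | intermediate
12 | N-methoxy-N-methylpropanamide | CCC(=O)N(C)OC | starting material
13 | alkenyllithium from 8 (Li in place of I, geometry retained: Li cis to the CH(CH3) carbon, 4S) | C/C([Li])=C/[C@H](C)CO[Si](C)(C)C(C)(C)C | intermediate (not isolated)
14 | (4Z,6S)-7-[(tert-butyldimethylsilyl)oxy]-4,6-dimethylhept-4-en-3-one | CCC(=O)/C(C)=C\[C@H](C)CO[Si](C)(C)C(C)(C)C | intermediate
15 | (3R,4Z,6S)-7-[(tert-butyldimethylsilyl)oxy]-4,6-dimethylhept-4-en-3-ol | CC[C@@H](O)/C(C)=C\[C@H](C)CO[Si](C)(C)C(C)(C)C | intermediate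
16 | (3R,4Z,6S)-7-[(tert-butyldimethylsilyl)oxy]-4,6-dimethylhept-4-en-3-yl (2S,3Z)-4-iodo-2-methylpent-3-enoate | CC[C@@H](OC(=O)[C@@H](C)/C=C(C)\I)/C(C)=C\[C@H](C)CO[Si](C)(C)C(C)(C)C | intermediate
17 | (3R,4Z,6S)-7-hydroxy-4,6-dimethylhept-4-en-3-yl (2S,3Z)-4-iodo-2-methylpent-3-enoate | CC[C@@H](OC(=O)[C@@H](C)/C=C(C)\I)/C(C)=C\[C@H](C)CO | intermediate
18 | (3R,4Z,6S)-4,6-dimethyl-7-oxohept-4-en-3-yl (2S,3Z)-4-iodo-2-methylpent-3-enoate | CC[C@@H](OC(=O)[C@@H](C)/C=C(C)\I)/C(C)=C\[C@H](C)C=O | intermediate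
19 | (3S,4Z,6R,7S,8Z,10R)-10-ethyl-6-hydroxy-3,5,7,9-tetramethyl-3,6,7,10-tetrahydro-2H-oxecin-2-one | CC[C@H]1OC(=O)[C@@H](C)/C=C(C)\[C@H](O)[C@@H](C)/C=C1/C | intermediate
20 | (3S,4Z,6R,7S,8Z,10R)-6-[(tert-butyldimethylsilyl)oxy]-10-ethyl-3,5,7,9-tetramethyl-3,6,7,10-tetrahydro-2H-oxecin-2-one (precursor of the key step) | CC[C@H]1OC(=O)[C@@H](C)/C=C(C)\[C@H](O[Si](C)(C)C(C)(C)C)[C@@H](C)/C=C1/C | intermediate
21 | trimethylsilyl ketene acetal of 20 (endocyclic C7=C1 bond, ring oxygen cis to C6) | CC[C@H]1O/C(O[Si](C)(C)C)=C(C)\C=C(C)/[C@H](O[Si](C)(C)C(C)(C)C)[C@@H](C)/C=C1/C | intermediate (not isolated)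
22 | trimethylsilyl ester of 23 | CC/C=C(\C)[C@H]1[C@H](C)[C@@H](O[Si](C)(C)C(C)(C)C)C(C)=C[C@@]1(C)C(=O)O[Si](C)(C)C | intermediate (not isolated)
23 | (1R,4R,5S,6R)-4-[(tert-butyldimethylsilyl)oxy]-1,3,5-trimethyl-6-[(2E)-pent-2-en-2-yl]cyclohex-2-ene-1-carboxylic acid (product of the key step) | CC/C=C(\C)[C@H]1[C@H](C)[C@@H](O[Si](C)(C)C(C)(C)C)C(C)=C[C@@]1(C)C(=O)O | intermediate
24 | {(1R,4R,5S,6R)-4-[(tert-butyldimethylsilyl)oxy]-1,3,5-trimethyl-6-[(2E)-pent-2-en-2-yl]cyclohex-2-en-1-yl}methanol | CC/C=C(\C)[C@H]1[C@H](C)[C@@H](O[Si](C)(C)C(C)(C)C)C(C)=C[C@@]1(C)CO | intermediate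
25 | (1R,4R,5S,6R)-4-[(tert-butyldimethylsilyl)oxy]-1,3,5-trimethyl-6-[(2E)-pent-2-en-2-yl]cyclohex-2-ene-1-carbaldehyde | CC/C=C(\C)[C@H]1[C@H](C)[C@@H](O[Si](C)(C)C(C)(C)C)C(C)=C[C@@]1(C)C=O | intermediate
26 | methyl 2-methyl-3-oxopentanoate | CCC(=O)C(C)C(=O)OC | starting material
27 | sodium lithium dianion of 26 (dienolate, nucleophilic at C4) | CC=C([O-])C(C)=C([O-])OC.[Na+].[Li+] | intermediate (not isolated)
28 | methyl 5-hydroxy-2,4-dimethyl-3-oxo-5-{(1R,4R,5S,6R)-4-[(tert-butyldimethylsilyl)oxy]-1,3,5-trimethyl-6-[(2E)-pent-2-en-2-yl]cyclohex-2-en-1-yl}pentanoate (epimer mixture at chain C2, C4, C5) | CC/C=C(\C)[C@H]1[C@H](C)[C@@H](O[Si](C)(C)C(C)(C)C)C(C)=C[C@@]1(C)C(O)C(C)C(=O)C(C)C(=O)OC | intermediate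
29 | methyl 2,4-dimethyl-3,5-dioxo-5-{(1R,4R,5S,6R)-4-[(tert-butyldimethylsilyl)oxy]-1,3,5-trimethyl-6-[(2E)-pent-2-en-2-yl]cyclohex-2-en-1-yl}pentanoate (epimer mixture at chain C2, C4) | CC/C=C(\C)[C@H]1[C@H](C)[C@@H](O[Si](C)(C)C(C)(C)C)C(C)=C[C@@]1(C)C(=O)C(C)C(=O)C(C)C(=O)OC | intermediate
30 | 4-hydroxy-3,5-dimethyl-6-{(1R,4R,5S,6R)-4-[(tert-butyldimethylsilyl)oxy]-1,3,5-trimethyl-6-[(2E)-pent-2-en-2-yl]cyclohex-2-en-1-yl}-2H-pyran-2-one | CC/C=C(\C)[C@H]1[C@H](C)[C@@H](O[Si](C)(C)C(C)(C)C)C(C)=C[C@@]1(C)C2=C(C)C(O)=C(C)C(=O)O2 | intermediate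
31 | 2-methoxy-3,5-dimethyl-6-{(1R,4R,5S,6R)-4-[(tert-butyldimethylsilyl)oxy]-1,3,5-trimethyl-6-[(2E)-pent-2-en-2-yl]cyclohex-2-en-1-yl}-4H-pyran-4-one | CC/C=C(\C)[C@H]1[C@H](C)[C@@H](O[Si](C)(C)C(C)(C)C)C(C)=C[C@@]1(C)c1oc(OC)c(C)c(=O)c1C | intermediate
32 | 2-{(1R,4R,5S,6R)-4-hydroxy-1,3,5-trimethyl-6-[(2E)-pent-2-en-2-yl]cyclohex-2-en-1-yl}-6-methoxy-3,5-dimethyl-4H-pyran-4-one | CC/C=C(\C)[C@H]1[C@H](C)[C@@H](O)C(C)=C[C@@]1(C)c1oc(OC)c(C)c(=O)c1C | intermediate
33 | 2-methoxy-3,5-dimethyl-6-{(1R,5S,6R)-1,3,5-trimethyl-4-oxo-6-[(2E)-pent-2-en-2-yl]cyclohex-2-en-1-yl}-4H-pyran-4-one | CC/C=C(\C)[C@H]1[C@H](C)C(=O)C(C)=C[C@@]1(C)c1oc(OC)c(C)c(=O)c1C | intermediate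
34 | potassium cross-conjugated dienolate of 33 (C3=C4–O−) | CC/C=C(\C)[C@H]1C(C)=C([O-])C(C)=C[C@@]1(C)c1oc(OC)c(C)c(=O)c1C.[K+] | intermediate (not isolated)
35 | 2-{(1R,5S,6R)-5-hydroxy-1,3,5-trimethyl-4-oxo-6-[(2E)-pent-2-en-2-yl]cyclohex-2-en-1-yl}-6-methoxy-3,5-dimethyl-4H-pyran-4-one | CC/C=C(\C)[C@H]1[C@](C)(O)C(=O)C(C)=C[C@@]1(C)c1oc(OC)c(C)c(=O)c1C | intermediate
36 | 2-{(1R,4S,5S,6R)-4,5-dihydroxy-1,3,5-trimethyl-6-[(2E)-pent-2-en-2-yl]cyclohex-2-en-1-yl}-6-methoxy-3,5-dimethyl-4H-pyran-4-one (trans-diol) | CC/C=C(\C)[C@H]1[C@](C)(O)[C@@H](O)C(C)=C[C@@]1(C)c1oc(OC)c(C)c(=O)c1C | intermediate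
37 | C4 methanesulfonate of 36 | CC/C=C(\C)[C@H]1[C@](C)(O)[C@@H](OS(C)(=O)=O)C(C)=C[C@@]1(C)c1oc(OC)c(C)c(=O)c1C | intermediate (not isolated)
38 | 2-methoxy-3,5-dimethyl-6-{(1S,2R,3R,6R)-1,3,5-trimethyl-2-[(2E)-pent-2-en-2-yl]-7-oxabicyclo[4.1.0]hept-4-en-3-yl}-4H-pyran-4-one (CNP0352631.1; C1 R, C2 R, C3 S, C4 R in the locants above) | CC/C=C(\C)[C@H]1[C@]2(C)O[C@@H]2C(C)=C[C@@]1(C)c1oc(OC)c(C)c(=O)c1C | target

**Count and risks**

Total: 24 steps. Longest linear sequence: 22 steps (1–3, 6–24); steps 4 and 5 are the short branch to acid 11.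

Step 11 (most at risk). What may go wrong: oligomerisation competing with closure of the strained ten-membered ring, epimerisation of the aldehyde α-centre before the aldehyde is trapped, and acyl migration of the new C4 alkoxide onto the lactone carbonyl (contraction to a six-membered lactone). Fallback: the ring is closed at the ester C–O bond instead of C4–C5; it sets out from 15 and 8 and comes back at 20. Compound 15 is desilylated (CSA, MeOH) to (2S,3Z,5R)-2,4-dimethylhept-3-ene-1,5-diol F1 and silylated twice (TESCl, imidazole) to the bis(triethylsilyl) ether F2. Swern oxidation, which cleaves and oxidises only the primary triethylsilyl ether, gives (2S,3Z,5R)-2,4-dimethyl-5-[(triethylsilyl)oxy]hept-3-enal F3. Alkenyllithium 13 (from 8, t-BuLi, Et2O, −78 °C) adds under Felkin–Anh control to give the C4 carbinol F4, which TBSOTf/2,6-lutidine converts into the tris-silyl ether F5. HF·pyridine removes the primary TBS and the allylic triethylsilyl group but not the hindered C4 TBS ether, giving the diol F6. TEMPO/PhI(OAc)2 in aqueous acetonitrile oxidises only the primary alcohol, to the seco acid F7, and Shiina macrolactonisation (2-methyl-6-nitrobenzoic anhydride, DMAP, CH2Cl2, slow addition, rt) gives 20. In this sequence the C4 hydroxyl is never free next to an acyl group.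

Step 13. What may go wrong: vinylogous β-elimination of the C4 silyloxy group from the dienolate before it is silylated, or a transannular rearrangement slow enough for the ketene acetal to decompose or to leak through a non-boat path. Fallback: the two C–C bonds are made in the opposite order; it sets out from 16 and comes back at 24. Open-chain Ireland–Claisen rearrangement of 16 (LDA, TMSCl, THF or THF–DMPU, −78 °C → rt) gives the acid F8. The transition state is now a chair, so the ketene acetal geometry must be set by the enolisation conditions, while the carbinol centre still fixes C2 and the E alkene. TMSCHN2 gives the methyl ester F9, buffered HF·pyridine the hydroxy ester F10, and immediate Dess–Martin oxidation the aldehyde F11. Intramolecular NHK closure, now of a six-membered ring, gives the cyclohexenol F12; TBSOTf/2,6-lutidine gives the silyl ether F13, and LiAlH4 reduction gives 24.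

Step 22. What may go wrong: slow oxygen transfer to the fully substituted, flanked enolate carbon, so that addition of the enolate to the sulfonimine by-product takes over, or the axial C1 methyl group on the desired face erodes facial control. Fallback: oxygen is introduced by alkene epoxidation instead of enolate oxidation; it sets out from 32 and comes back at 38. Burgess dehydration of 32 (syn elimination across C3–H and C4–OH, which are cis) gives the cyclohexa-2,4-diene F14. One equivalent of dimethyldioxirane at low temperature should then epoxidise the less hindered ring double bond C3=C4 from the face anti to the pentenyl group and give 38 directly. Chemoselectivity over C5=C6 (next to the quaternary centre) and over the side-chain alkene would have to be established on this substrate.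

**Further compounds**

F1 | step 11 | (2S,3Z,5R)-2,4-dimethylhept-3-ene-1,5-diol | CC[C@@H](O)/C(C)=C\[C@H](C)CO
F2 | step 11 | (2S,3Z,5R)-2,4-dimethyl-1,5-bis[(triethylsilyl)oxy]hept-3-ene | CC[C@@H](O[Si](CC)(CC)CC)/C(C)=C\[C@H](C)CO[Si](CC)(CC)CC
F3 | step 11 | (2S,3Z,5R)-2,4-dimethyl-5-[(triethylsilyl)oxy]hept-3-enal | CC[C@@H](O[Si](CC)(CC)CC)/C(C)=C\[C@H](C)C=O
F4 | step 11 | (2S,3Z,5R,6S,7Z,9R)-1-[(tert-butyldimethylsilyl)oxy]-2,4,6,8-tetramethyl-9-[(triethylsilyl)oxy]undeca-3,7-dien-5-ol | CC[C@@H](O[Si](CC)(CC)CC)/C(C)=C\[C@H](C)[C@@H](O)/C(C)=C\[C@H](C)CO[Si](C)(C)C(C)(C)C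
F5 | step 11 | (2S,3Z,5R,6S,7Z,9R)-1,5-bis[(tert-butyldimethylsilyl)oxy]-2,4,6,8-tetramethyl-9-[(triethylsilyl)oxy]undeca-3,7-diene | CC[C@@H](O[Si](CC)(CC)CC)/C(C)=C\[C@H](C)[C@@H](O[Si](C)(C)C(C)(C)C)/C(C)=C\[C@H](C)CO[Si](C)(C)C(C)(C)C
F6 | step 11 | (2S,3Z,5R,6S,7Z,9R)-5-[(tert-butyldimethylsilyl)oxy]-2,4,6,8-tetramethylundeca-3,7-diene-1,9-diol | CC[C@@H](O)/C(C)=C\[C@H](C)[C@@H](O[Si](C)(C)C(C)(C)C)/C(C)=C\[C@H](C)CO
F7 | step 11 | (2S,3Z,5R,6S,7Z,9R)-5-[(tert-butyldimethylsilyl)oxy]-9-hydroxy-2,4,6,8-tetramethylundeca-3,7-dienoic acid | CC[C@@H](O)/C(C)=C\[C@H](C)[C@@H](O[Si](C)(C)C(C)(C)C)/C(C)=C\[C@H](C)C(=O)O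
F8 | step 13 | (2S,3R,4S)-5-[(tert-butyldimethylsilyl)oxy]-2-[(Z)-2-iodoprop-1-en-1-yl]-2,4-dimethyl-3-[(2E)-pent-2-en-2-yl]pentanoic acid | CC/C=C(\C)[C@@H]([C@H](C)CO[Si](C)(C)C(C)(C)C)[C@@](C)(/C=C(C)\I)C(=O)O
F9 | step 13 | methyl (2S,3R,4S)-5-[(tert-butyldimethylsilyl)oxy]-2-[(Z)-2-iodoprop-1-en-1-yl]-2,4-dimethyl-3-[(2E)-pent-2-en-2-yl]pentanoate | CC/C=C(\C)[C@@H]([C@H](C)CO[Si](C)(C)C(C)(C)C)[C@@](C)(/C=C(C)\I)C(=O)OC
F10 | step 13 | methyl (2S,3R,4S)-5-hydroxy-2-[(Z)-2-iodoprop-1-en-1-yl]-2,4-dimethyl-3-[(2E)-pent-2-en-2-yl]pentanoate | CC/C=C(\C)[C@@H]([C@H](C)CO)[C@@](C)(/C=C(C)\I)C(=O)OC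
F11 | step 13 | methyl (2S,3R,4S)-2-[(Z)-2-iodoprop-1-en-1-yl]-2,4-dimethyl-5-oxo-3-[(2E)-pent-2-en-2-yl]pentanoate | CC/C=C(\C)[C@@H]([C@H](C)C=O)[C@@](C)(/C=C(C)\I)C(=O)OC
F12 | step 13 | methyl (1R,4R,5S,6R)-4-hydroxy-1,3,5-trimethyl-6-[(2E)-pent-2-en-2-yl]cyclohex-2-ene-1-carboxylate | CC/C=C(\C)[C@H]1[C@H](C)[C@@H](O)C(C)=C[C@@]1(C)C(=O)OC
F13 | step 13 | methyl (1R,4R,5S,6R)-4-[(tert-butyldimethylsilyl)oxy]-1,3,5-trimethyl-6-[(2E)-pent-2-en-2-yl]cyclohex-2-ene-1-carboxylate | CC/C=C(\C)[C@H]1[C@H](C)[C@@H](O[Si](C)(C)C(C)(C)C)C(C)=C[C@@]1(C)C(=O)OC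
F14 | step 22 | 2-methoxy-3,5-dimethyl-6-{(1R,6S)-1,3,5-trimethyl-6-[(2E)-pent-2-en-2-yl]cyclohexa-2,4-dien-1-yl}-4H-pyran-4-one | CC/C=C(\C)[C@H]1C(C)=CC(C)=C[C@@]1(C)c1oc(OC)c(C)c(=O)c1C
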